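**Assumption.** The SMILES is (+)-azimine, the head-to-tail cyclic dimer of (2R,5S,6S)-azimic acid. Open-chain intermediates are numbered along the C12 chain: C1 = methyl, C2 = C–N, C3 = C–O, C6 = the second carbon on N, C12 = carboxyl carbon.

## Retrosynthetic overview

1. Azimine ⇐ hydrogenolysis of its N,N'-bis-Cbz derivative ⇐ head-to-tail cyclodimerisation of N-Cbz-azimic acid; the 22-membered dilactone is formed last.
2. N-Cbz-azimic acid ⇐ all-cis piperidine diol ⇐ one-pot hydrogenolysis and intramolecular reductive amination of an acyclic 2-amino-6-ketone; this closes the piperidine and sets C6.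
3. Amino ketone ⇐ C6 aldehyde + 6-(benzyloxy)hexyl Grignard reagent (C6–C7 bond), then oxidation.
4. C6 aldehyde ⇐ hydroboration of a homoallylic benzyl ether ⇐ key C3–C4 bond: chelation-controlled allylation of N,N-dibenzyl-L-alaninal with allyltrimethylsilane, which sets C3.
5. N,N-Dibenzyl-L-alaninal ⇐ L-alaninol, which supplies C2. Ring order: piperidine first, macrodiolide second.

## Route

Step 1
Reactants: 1 L-alaninol, (S)-2-aminopropan-1-ol
Product: 2 (S)-2-(dibenzylamino)propan-1-ol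
Conditions: BnBr (2.2 equiv), K2CO3, MeCN, reflux
Reagents that add atoms: benzyl bromide, BrCc1ccccc1
Why: Double SN2 N-alkylation stops at the hindered tertiary amine, K2CO3 does not alkylate the alcohol, and the chiral-pool stereocentre is not touched.

Step 2
Reactants: 2 (S)-2-(dibenzylamino)propan-1-ol
Product: 3 (S)-2-(dibenzylamino)propanal
Conditions: (COCl)2, DMSO, CH2Cl2, −78 °C; Et3N, −78 → 0 °C; used crude at once
Reagents that add atoms: none
Why: Swern oxidation gives the N,N-dibenzyl α-amino aldehyde, which keeps its configuration when kept cold and not chromatographed.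

Step 3
Reactants: 3 (S)-2-(dibenzylamino)propanal; 4 allyltrimethylsilane
Product: 5 (4S,5S)-5-(dibenzylamino)hex-1-en-4-ol
Conditions: SnCl4 (1.1 equiv), CH2Cl2, −78 °C, 10 min; then 4 (1.5 equiv), −78 °C; aq. NaHCO3
Reagents that add atoms: none
Why: Hosomi–Sakurai carbonyl allylation under chelation control, in which SnCl4 ties C=O and NBn2 into a five-membered chelate and the allylsilane attacks the face opposite the methyl group, setting the carbinol (4S) syn to nitrogen (about 9:1 or better expected, minor anti isomer removed by chromatography).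

Step 4
Reactants: 5 (4S,5S)-5-(dibenzylamino)hex-1-en-4-ol
Product: 6 (2S,3S)-N,N-dibenzyl-3-(benzyloxy)hex-5-en-2-amine
Conditions: NaH, BnBr, Bu4NI (cat.), THF/DMF, 0 °C → rt
Reagents that add atoms: benzyl bromide, BrCc1ccccc1
Why: Williamson etherification of the alkoxide is much faster than quaternisation of the hindered tertiary amine, and the benzyl ether can later leave in the same hydrogenolysis as the N-benzyl groups.

Step 5
Reactants: 6 (2S,3S)-N,N-dibenzyl-3-(benzyloxy)hex-5-en-2-amine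
Product: 8 (4S,5S)-4-(benzyloxy)-5-(dibenzylamino)hexan-1-ol, via B-alkyl-9-BBN adduct 7 (not isolated)
Conditions: 9-BBN (1.5 equiv), THF, 0 °C → rt; then 3 M NaOH, 30% H2O2, 0 °C → rt
Reagents that add atoms: hydrogen peroxide, OO
Why: Anti-Markovnikov hydroboration–oxidation of the terminal alkene with bulky 9-BBN turns the allyl terminus into the primary C6 alcohol without touching the ether or amine.

Step 6
Reactants: 8 (4S,5S)-4-(benzyloxy)-5-(dibenzylamino)hexan-1-ol
Product: 9 (4S,5S)-4-(benzyloxy)-5-(dibenzylamino)hexanal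
Conditions: (COCl)2, DMSO, CH2Cl2, −78 °C; Et3N, −78 → 0 °C
Reagents that add atoms: none
Why: Swern oxidation stops at the aldehyde and tolerates tertiary amines and benzyl ethers.

Step 7
Reactants: 9 (4S,5S)-4-(benzyloxy)-5-(dibenzylamino)hexanal; 10 benzyl 6-bromohexyl ether
Product: 12 (2S,3S)-3,12-bis(benzyloxy)-2-(dibenzylamino)dodecan-6-ol (both C6 epimers), via Grignard reagent 11 (not isolated)
Conditions: 10 (1.6 equiv), Mg, THF, 40 °C; then 9, THF, −78 → 0 °C; aq. NH4Cl
Reagents that add atoms: none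
Why: Grignard addition to the unhindered aldehyde completes the C12 chain, and the C6 epimer mixture is of no consequence because the carbinol is oxidised next.

Step 8
Reactants: 12 (2S,3S)-3,12-bis(benzyloxy)-2-(dibenzylamino)dodecan-6-ol
Product: 13 (2S,3S)-3,12-bis(benzyloxy)-2-(dibenzylamino)dodecan-6-one
Conditions: (COCl)2, DMSO, CH2Cl2, −78 °C; Et3N, −78 → 0 °C
Reagents that add atoms: none
Why: Swern oxidation converges both epimers on one ketone whose carbonyl sits 1,5 to the masked amine, ready for ring closure.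

Step 9
Reactants: 13 (2S,3S)-3,12-bis(benzyloxy)-2-(dibenzylamino)dodecan-6-one
Product: 16 (2S,3S,6R)-6-(6-hydroxyhexyl)-2-methylpiperidin-3-ol, via amino ketone 14 (not isolated), via cyclic imine 15 (not isolated)
Conditions: H2 (4 atm), Pd(OH)2/C, MeOH/AcOH 9:1, rt, 24–48 h; filtration, basic ion-exchange work-up
Reagents that add atoms: none
Why: Hydrogenolysis of the four benzyl groups frees the amine, which condenses with the C6 ketone, and hydrogen then adds to the cyclic imine (intramolecular reductive amination) from the face opposite the C2 methyl and C3 oxygen, so C6 (R) carries its chain cis to both.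

Step 10
Reactants: 16 (2S,3S,6R)-6-(6-hydroxyhexyl)-2-methylpiperidin-3-ol
Product: 17 benzyl (2S,3S,6R)-3-hydroxy-6-(6-hydroxyhexyl)-2-methylpiperidine-1-carboxylate
Conditions: CbzCl (1.3 equiv), Na2CO3, THF/H2O 1:1, 0 °C → rt
Reagents that add atoms: benzyl chloroformate, O=C(Cl)OCc1ccccc1
Why: Schotten–Baumann carbamoylation is selective for the amine over both alcohols and masks nitrogen for the acylation chemistry to come.

Step 11
Reactants: 17 benzyl (2S,3S,6R)-3-hydroxy-6-(6-hydroxyhexyl)-2-methylpiperidine-1-carboxylate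
Product: 18 N-Cbz-azimic acid, 6-[(2R,5S,6S)-1-[(benzyloxy)carbonyl]-5-hydroxy-6-methylpiperidin-2-yl]hexanoic acid
Conditions: TEMPO (0.2 equiv), PhI(OAc)2 (2.2 equiv), MeCN/H2O 1:1, 0 °C → rt
Reagents that add atoms: water, O
Why: Oxoammonium (TEMPO) oxidation is strongly selective for the primary alcohol, taking it through the aldehyde hydrate to the acid while the hindered ring secondary alcohol is left alone.

Step 12
Reactants: 18 N-Cbz-azimic acid (two molecules)
Product: 21 N,N'-bis(benzyloxycarbonyl)azimine, via mixed anhydride 19 (not isolated), via linear dimer 20 (not isolated)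
Conditions: 2,4,6-trichlorobenzoyl chloride (1.2 equiv), Et3N (1.5 equiv), THF, rt, 2 h; then slow addition to DMAP (5 equiv), toluene, 90 °C, final concentration about 5 mM
Reagents that add atoms: none
Why: Yamaguchi lactonisation run as a cyclodimerisation, in which the strained 11-membered monolactone is disfavoured, so the activated acid first acylates the C5-OH of a second molecule and the linear dimer then closes to the 22-membered dilactone with retention at every stereocentre.

Step 13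
Reactants: 21 N,N'-bis(benzyloxycarbonyl)azimine
Product: 22 (+)-azimine
Conditions: H2 (1 atm), Pd/C, MeOH, rt
Reagents that add atoms: none
Why: Hydrogenolysis of the two benzyl carbamates releases toluene and CO2 under neutral conditions that leave the lactones and all six stereocentres untouched.

## Compound list

1 | L-alaninol, (S)-2-aminopropan-1-ol | C[C@H](N)CO | starting material
2 | (S)-2-(dibenzylamino)propan-1-ol | C[C@H](N(Cc1ccccc1)Cc1ccccc1)CO | intermediate
3 | (S)-2-(dibenzylamino)propanal | C[C@H](N(Cc1ccccc1)Cc1ccccc1)C=O | intermediate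
4 | allyltrimethylsilane | C=CC[Si](C)(C)C | starting material
5 | (4S,5S)-5-(dibenzylamino)hex-1-en-4-ol | C[C@H](N(Cc1ccccc1)Cc1ccccc1)[C@@H](O)CC=C | intermediate
6 | (2S,3S)-N,N-dibenzyl-3-(benzyloxy)hex-5-en-2-amine | C[C@H](N(Cc1ccccc1)Cc1ccccc1)[C@@H](OCc1ccccc1)CC=C | intermediate
7 | 9-[(4S,5S)-4-(benzyloxy)-5-(dibenzylamino)hexyl]-9-borabicyclo[3.3.1]nonane (not isolated) | C[C@H](N(Cc1ccccc1)Cc1ccccc1)[C@@H](OCc1ccccc1)CCCB1C2CCCC1CCC2 | intermediate
8 | (4S,5S)-4-(benzyloxy)-5-(dibenzylamino)hexan-1-ol | C[C@H](N(Cc1ccccc1)Cc1ccccc1)[C@@H](OCc1ccccc1)CCCO | intermediate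
9 | (4S,5S)-4-(benzyloxy)-5-(dibenzylamino)hexanal | C[C@H](N(Cc1ccccc1)Cc1ccccc1)[C@@H](OCc1ccccc1)CCC=O | intermediate
10 | benzyl 6-bromohexyl ether | BrCCCCCCOCc1ccccc1 | starting material
11 | [6-(benzyloxy)hexyl]magnesium bromide (not isolated) | Br[Mg]CCCCCCOCc1ccccc1 | intermediate
12 | (2S,3S)-3,12-bis(benzyloxy)-2-(dibenzylamino)dodecan-6-ol, both C6 epimers | C[C@H](N(Cc1ccccc1)Cc1ccccc1)[C@@H](OCc1ccccc1)CCC(O)CCCCCCOCc1ccccc1 | intermediate
13 | (2S,3S)-3,12-bis(benzyloxy)-2-(dibenzylamino)dodecan-6-one | C[C@H](N(Cc1ccccc1)Cc1ccccc1)[C@@H](OCc1ccccc1)CCC(=O)CCCCCCOCc1ccccc1 | intermediate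
14 | (2S,3S)-2-amino-3,12-dihydroxydodecan-6-one (not isolated) | C[C@H](N)[C@@H](O)CCC(=O)CCCCCCO | intermediate
15 | (2S,3S)-6-(6-hydroxyhexyl)-2-methyl-2,3,4,5-tetrahydropyridin-3-ol (not isolated) | C[C@@H]1N=C(CCCCCCO)CC[C@@H]1O | intermediate
16 | (2S,3S,6R)-6-(6-hydroxyhexyl)-2-methylpiperidin-3-ol, all-cis | C[C@@H]1N[C@H](CCCCCCO)CC[C@@H]1O | intermediate
17 | benzyl (2S,3S,6R)-3-hydroxy-6-(6-hydroxyhexyl)-2-methylpiperidine-1-carboxylate | C[C@@H]1N(C(=O)OCc2ccccc2)[C@H](CCCCCCO)CC[C@@H]1O | intermediate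
18 | N-Cbz-azimic acid, 6-[(2R,5S,6S)-1-[(benzyloxy)carbonyl]-5-hydroxy-6-methylpiperidin-2-yl]hexanoic acid | C[C@@H]1N(C(=O)OCc2ccccc2)[C@H](CCCCCC(=O)O)CC[C@@H]1O | intermediate
19 | mixed anhydride of 18 with 2,4,6-trichlorobenzoic acid (not isolated) | C[C@@H]1N(C(=O)OCc2ccccc2)[C@H](CCCCCC(=O)OC(=O)c2c(Cl)cc(Cl)cc2Cl)CC[C@@H]1O | intermediate
20 | linear dimer: one unit of 18 (ring OH free) esterified through its carboxyl to the ring oxygen of a second unit, whose carboxyl is the 2,4,6-trichlorobenzoic mixed anhydride (not isolated) | C[C@@H]1N(C(=O)OCc2ccccc2)[C@H](CCCCCC(=O)O[C@H]3CC[C@@H](CCCCCC(=O)OC(=O)c4c(Cl)cc(Cl)cc4Cl)N(C(=O)OCc4ccccc4)[C@H]3C)CC[C@@H]1O | intermediate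
21 | N,N'-bis(benzyloxycarbonyl)azimine, the 22-membered dilactone with both nitrogens as benzyl carbamates | C[C@@H]1N(C(=O)OCc4ccccc4)[C@@H]2CCCCCC(=O)O[C@H]3CC[C@@H](CCCCCC(=O)O[C@H]1CC2)N(C(=O)OCc4ccccc4)[C@H]3C | intermediate
22 | (+)-azimine (CNP0219883.1) | C[C@@H]1N[C@@H]2CCCCCC(=O)O[C@H]3CC[C@@H](CCCCCC(=O)O[C@H]1CC2)N[C@H]3C | target

## Step count and risks

Total steps: 13. Longest linear sequence: 13 steps, from 1 to 22; compounds 4 and 10 are bought.

**Step 3 (syn selectivity of the chelation-controlled allylation; possible erosion of 3).** The fallback sets out from 3 and comes back at 5. Aldehyde 3 is treated with CH2=CHCH2MgBr in Et2O at −78 °C, which adds without chelation (Felkin–Anh) to give mainly the anti alcohol (4R,5S)-5-(dibenzylamino)hex-1-en-4-ol F1. This alcohol, or any syn/anti mixture from step 3, is oxidised with Dess–Martin periodinane and NaHCO3 in CH2Cl2 at 0 °C to the ketone (S)-5-(dibenzylamino)hex-1-en-4-one F2; the buffer avoids alkene migration and epimerisation. NaBH4 in MeOH at −20 °C then reduces F2 under Felkin–Anh control, now with hydride as the incoming group, to the syn alcohol 5. The carbinol configuration is thus set by reduction instead of by the C–C bond formation.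

**Step 11 (primary-over-secondary selectivity of the oxidation).** The fallback sets out from 17 and comes back at 18. Diol 17 is bis-silylated (TBSOTf, 2,6-lutidine, CH2Cl2, 0 °C) to benzyl (2S,3S,6R)-3-[(tert-butyldimethylsilyl)oxy]-6-[6-[(tert-butyldimethylsilyl)oxy]hexyl]-2-methylpiperidine-1-carboxylate F3. The primary silyl ether is cleaved selectively (HF·pyridine, pyridine/THF, 0 °C) to benzyl (2S,3S,6R)-3-[(tert-butyldimethylsilyl)oxy]-6-(6-hydroxyhexyl)-2-methylpiperidine-1-carboxylate F4. The only free alcohol is oxidised (TEMPO, PhI(OAc)2, MeCN/H2O) to 6-[(2R,5S,6S)-1-[(benzyloxy)carbonyl]-5-[(tert-butyldimethylsilyl)oxy]-6-methylpiperidin-2-yl]hexanoic acid F5. Aqueous HF in MeCN then removes the secondary silyl ether to give 18.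

**Step 12 (oligomers instead of the cyclic dimer).** The fallback sets out from 18 and comes back at 20, building the linear dimer stepwise.
- One half of 18 is esterified with excess Me3SiCH2CH2OH (EDC·HCl, DMAP cat., CH2Cl2) to 2-(trimethylsilyl)ethyl 6-[(2R,5S,6S)-1-[(benzyloxy)carbonyl]-5-hydroxy-6-methylpiperidin-2-yl]hexanoate F6.
- The other half is silylated with Et3SiCl and imidazole in DMF to triethylsilyl 6-[(2R,5S,6S)-1-[(benzyloxy)carbonyl]-6-methyl-5-[(triethylsilyl)oxy]piperidin-2-yl]hexanoate F7. Its silyl ester is cleaved with K2CO3 in MeOH/H2O at 0 °C to 6-[(2R,5S,6S)-1-[(benzyloxy)carbonyl]-6-methyl-5-[(triethylsilyl)oxy]piperidin-2-yl]hexanoic acid F8.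
- Steglich esterification of F8 with the ring hydroxyl of F6 (EDC·HCl, DMAP, CH2Cl2) gives the protected linear dimer F9.
- Bu4NF in THF removes the triethylsilyl ether and the 2-(trimethylsilyl)ethyl ester in one operation to give the linear hydroxy acid dimer F10.
- F10 with 2,4,6-trichlorobenzoyl chloride and Et3N gives the mixed anhydride 20, which is closed to 21 with DMAP in toluene at high dilution (about 1 mM) as in step 12.

## Further compounds

F1 | step 3 | (4R,5S)-5-(dibenzylamino)hex-1-en-4-ol | C[C@H](N(Cc1ccccc1)Cc1ccccc1)[C@H](O)CC=C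
F2 | step 3 | (S)-5-(dibenzylamino)hex-1-en-4-one | C[C@H](N(Cc1ccccc1)Cc1ccccc1)C(=O)CC=C
F3 | step 11 | benzyl (2S,3S,6R)-3-[(tert-butyldimethylsilyl)oxy]-6-[6-[(tert-butyldimethylsilyl)oxy]hexyl]-2-methylpiperidine-1-carboxylate | C[C@@H]1N(C(=O)OCc2ccccc2)[C@H](CCCCCCO[Si](C)(C)C(C)(C)C)CC[C@@H]1O[Si](C)(C)C(C)(C)C
F4 | step 11 | benzyl (2S,3S,6R)-3-[(tert-butyldimethylsilyl)oxy]-6-(6-hydroxyhexyl)-2-methylpiperidine-1-carboxylate | C[C@@H]1N(C(=O)OCc2ccccc2)[C@H](CCCCCCO)CC[C@@H]1O[Si](C)(C)C(C)(C)C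
F5 | step 11 | 6-[(2R,5S,6S)-1-[(benzyloxy)carbonyl]-5-[(tert-butyldimethylsilyl)oxy]-6-methylpiperidin-2-yl]hexanoic acid | C[C@@H]1N(C(=O)OCc2ccccc2)[C@H](CCCCCC(=O)O)CC[C@@H]1O[Si](C)(C)C(C)(C)C
F6 | step 12 | 2-(trimethylsilyl)ethyl 6-[(2R,5S,6S)-1-[(benzyloxy)carbonyl]-5-hydroxy-6-methylpiperidin-2-yl]hexanoate | C[C@@H]1N(C(=O)OCc2ccccc2)[C@H](CCCCCC(=O)OCC[Si](C)(C)C)CC[C@@H]1O
F7 | step 12 | triethylsilyl 6-[(2R,5S,6S)-1-[(benzyloxy)carbonyl]-6-methyl-5-[(triethylsilyl)oxy]piperidin-2-yl]hexanoate | C[C@@H]1N(C(=O)OCc2ccccc2)[C@H](CCCCCC(=O)O[Si](CC)(CC)CC)CC[C@@H]1O[Si](CC)(CC)CC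
F8 | step 12 | 6-[(2R,5S,6S)-1-[(benzyloxy)carbonyl]-6-methyl-5-[(triethylsilyl)oxy]piperidin-2-yl]hexanoic acid | C[C@@H]1N(C(=O)OCc2ccccc2)[C@H](CCCCCC(=O)O[Si](CC)(CC)CC)CC[C@@H]1O[Si](CC)(CC)CC
F9 | step 12 | protected linear dimer: carboxyl of F8 esterified to the ring oxygen of F6 (triethylsilyl ether on one unit, 2-(trimethylsilyl)ethyl ester on the other) | C[C@@H]1N(C(=O)OCc2ccccc2)[C@H](CCCCCC(=O)O[C@H]3CC[C@@H](CCCCCC(=O)OCC[Si](C)(C)C)N(C(=O)OCc4ccccc4)[C@H]3C)CC[C@@H]1O[Si](CC)(CC)CC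
F10 | step 12 | linear hydroxy acid dimer of N-Cbz-azimic acid (one free ring OH, one free carboxyl) | C[C@@H]1N(C(=O)OCc2ccccc2)[C@H](CCCCCC(=O)O[C@H]3CC[C@@H](CCCCCC(=O)O)N(C(=O)OCc4ccccc4)[C@H]3C)CC[C@@H]1O
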